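The all-cis tetralin is traced through a 3,4-dihydronaphthalene diester to an open, achiral diene by cutting C4–C4a of ring B. The cut exploits a degeneracy. Ring A (C4a–C8a) and the pendant aryl on C1 differ only once C4 is tied to C4a, and in the open form both are 3,4-dimethoxyphenyl groups on one carbon. The precursor, a 1,1-diaryl-2,3-bis(methoxycarbonyl)buta-1,3-diene, therefore has neither alkene geometry nor a stereocentre. In one operation a chiral SnCl4–BINOL acid lets the arene carbon para to a methoxy group add to the terminal CH2 (C4), closing ring B, and protonates the resulting ester enol at C3 on one face. C1 and C2 are then relayed from C3 by syn hydrogenation.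

Key step: step 5

Numbering remark: the tetralin numbering of the target is used for all compounds. C1 bears the aryl group, C2 and C3 bear the one-carbon side chains, and C4 is the benzylic CH2. Ring A is the fused arene and ring B the carbocycle. The target is the all-cis (1S,2S,3R) isomer.

Assumption: the sense of induction of the BINOL·SnCl4 proton donor on this substrate class cannot be derived from precedent. The (R)-ligand is written, and its equally available (S)-antipode is used if a test run shows that it leads to (3R)-11.

Step 1
Reactants: 1 3,3',4,4'-tetramethoxybenzophenone; 2 dimethyl succinate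
Product: 4 3-(methoxycarbonyl)-4,4-bis(3,4-dimethoxyphenyl)but-3-enoic acid, via paraconic lactone ester 3 (not isolated)
Conditions: KOt-Bu, toluene, 70 °C; then aq. HCl
Reagents that add atoms: none
Why: Stobbe condensation, in which the succinate enolate adds to the diaryl ketone, the alkoxide lactonises to 3 and irreversible E1cB opening of the lactone gives the alkylidene half-ester; the sequence is standard for benzophenones and raises no E/Z question because both aryl groups are alike.

Step 2
Reactants: 4 3-(methoxycarbonyl)-4,4-bis(3,4-dimethoxyphenyl)but-3-enoic acid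
Product: 5 dimethyl 2-[bis(3,4-dimethoxyphenyl)methylidene]butanedioate
Conditions: MeI, K2CO3, DMF, rt
Reagents that add atoms: iodomethane, CI
Why: Carboxylate O-alkylation (SN2 on MeI) under weakly basic conditions leaves the tetrasubstituted alkene in place and avoids acid-induced relactonisation of the electron-rich diarylalkene, and since this carboxyl will flank C3, its alkyl group stays a free handle for tuning step 5 at no cost in steps.

Step 3
Reactants: 5 dimethyl 2-[bis(3,4-dimethoxyphenyl)methylidene]butanedioate; 6 N,N-dimethylmethyleneiminium iodide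
Product: 7 dimethyl 2-[bis(3,4-dimethoxyphenyl)methylidene]-3-[(dimethylamino)methyl]butanedioate (racemic)
Conditions: LiN(i-Pr)2 (LDA), THF, −78 °C; then 6, −78 °C → rt
Reagents that add atoms: none
Why: Mannich-type aminomethylation of a preformed lithium ester enolate, in which the C3 methylene is the only enolisable site and its α-carbon should react in preference to the fully substituted diaryl γ-carbon C1; the new stereocentre is racemic and is erased in step 4.

Step 4
Reactants: 7 dimethyl 2-[bis(3,4-dimethoxyphenyl)methylidene]-3-[(dimethylamino)methyl]butanedioate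
Product: 9 dimethyl 2-[bis(3,4-dimethoxyphenyl)methylidene]-3-methylidenebutanedioate, via trimethylammonium iodide 8 (not isolated)
Conditions: MeI, CH2Cl2, rt; then sat. aq. NaHCO3, rt, dark, trace BHT
Reagents that add atoms: iodomethane, CI (its methyl group and iodide appear in 8 only and are lost again on the way to 9)
Why: Exhaustive N-methylation followed by Hofmann-type E1cB elimination, in which the C3–H of 8 is activated by the ester and the adjacent alkene so that bicarbonate should suffice to expel trimethylamine, and 9 has no enolisable hydrogen left through which it could isomerise.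

Step 5
Reactants: 9 dimethyl 2-[bis(3,4-dimethoxyphenyl)methylidene]-3-methylidenebutanedioate
Product: 11 dimethyl (3R)-1-(3,4-dimethoxyphenyl)-6,7-dimethoxy-3,4-dihydronaphthalene-2,3-dicarboxylate, via tin-bound ester dienol 10 (not isolated)
Conditions: SnCl4 (1.5 equiv), (R)-3,3'-dibromo-BINOL (0.3 equiv), 4 Å MS, CH2Cl2, −40 → 0 °C, dark; cold pH 7 sodium phosphate buffer
Reagents that add atoms: none
Why: Proposed new method: SnCl4 is expected to bind both ester carbonyls of 9 as a seven-membered chelate, which lowers the LUMO of the α-substituted acrylate and also holds the C1=C2–C3=C4 diene s-cis, so that C4 lies over an ortho carbon of the aryl group cis to it. That carbon (C6', para to the 3'-methoxy group, the future C4a) attacks C4 in a 6-endo-trig Friedel–Crafts conjugate addition, which can equally be read as a polarised 6π closure of the aryl–C1=C2–C3=C4 triene, and loss of the arenium proton restores ring A and leaves the tin-bound dienol 10. The only new stereocentre, C3, is set when BINOL·SnCl4, a Lewis-acid-assisted Brønsted acid, hands its proton to one face of the flat enol carbon while the arenium proton recharges the ligand, so reagent control alone decides the configuration. The closest known reaction types are the SnCl4/BINOL-promoted tandem Friedel–Crafts conjugate addition and enantioselective protonation of α-substituted acrylates with indoles, the enantioselective protonation of enol derivatives by the same acid, and the Brønsted-acid cyclisation of bis(arylmethylidene)succinates to aryldihydronaphthalenes; new here is the intramolecular use on a diene diester with a veratryl nucleophile. The step needs ortho-site selectivity (secured by para activation and by the crowding of C2' between C1' and a methoxy group), α- over γ-protonation of the dienol (the kinetic preference of dienolates, which also keeps C1=C2 conjugated with both arenes and the C2 ester) and face selectivity, whereas no choice between the aryl groups arises because they are identical and only the cis one can reach C4. Low temperature, exclusion of light and a cold neutral quench are meant to keep the acidic allylic C3–H from re-enolising and to suppress an uncatalysed racemic photocyclisation.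

Step 6
Reactants: 11 dimethyl (3R)-1-(3,4-dimethoxyphenyl)-6,7-dimethoxy-3,4-dihydronaphthalene-2,3-dicarboxylate
Product: 12 dimethyl (1S,2S,3R)-1-(3,4-dimethoxyphenyl)-6,7-dimethoxy-1,2,3,4-tetrahydronaphthalene-2,3-dicarboxylate (all-cis)
Conditions: H2 (5 bar), 10% Pd/C, EtOAc, rt, 11 used without delay
Reagents that add atoms: none
Why: Heterogeneous catalytic hydrogenation with syn delivery of H2, in which allylic strain with the C2 ester holds the C3 ester pseudoaxial so that it shields one face of the half-chair and hydrogen adds to C1 and C2 from the other face, placing the aryl group and the C2 ester cis to each other and cis to the C3 ester (1S,2S), as is usual for 1-aryldihydronaphthalene lignan esters and lactones, while the neutral aprotic medium spares the C3–H.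

Step 7
Reactants: 12 dimethyl (1S,2S,3R)-1-(3,4-dimethoxyphenyl)-6,7-dimethoxy-1,2,3,4-tetrahydronaphthalene-2,3-dicarboxylate
Product: 13 [(1S,2S,3R)-1-(3,4-dimethoxyphenyl)-6,7-dimethoxy-1,2,3,4-tetrahydronaphthalene-2,3-diyl]dimethanol
Conditions: LiAlH4, THF, 0 °C (12 added to the hydride); then H2O, aq. NaOH
Reagents that add atoms: none
Why: Ester reduction by LiAlH4 breaks no bond at C1, C2 or C3, and slow addition of 12 to excess hydride in the cold should keep reduction faster than alkoxide-induced epimerisation of the crowded all-cis diester.

Step 8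
Reactants: 13 [(1S,2S,3R)-1-(3,4-dimethoxyphenyl)-6,7-dimethoxy-1,2,3,4-tetrahydronaphthalene-2,3-diyl]dimethanol
Product: 14 (1S,2S,3R)-1-(3,4-dimethoxyphenyl)-6,7-dimethoxy-2,3-bis(methoxymethyl)-1,2,3,4-tetrahydronaphthalene (target)
Conditions: NaH, MeI, THF, 0 °C → rt
Reagents that add atoms: iodomethane, CI
Why: Double Williamson ether synthesis on two primary alkoxides, with no leaving group present that could lead to a cyclic ether and no acidic C–H left at the three stereocentres.

Compound list
1 | 3,3',4,4'-tetramethoxybenzophenone | COc1ccc(C(=O)c2ccc(OC)c(OC)c2)cc1OC | starting material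
2 | dimethyl succinate | COC(=O)CCC(=O)OC | starting material
3 | methyl 2,2-bis(3,4-dimethoxyphenyl)-5-oxooxolane-3-carboxylate (racemic, not isolated) | COC(=O)C1CC(=O)OC1(c1ccc(OC)c(OC)c1)c1ccc(OC)c(OC)c1 | intermediate
4 | 3-(methoxycarbonyl)-4,4-bis(3,4-dimethoxyphenyl)but-3-enoic acid | COC(=O)C(CC(=O)O)=C(c1ccc(OC)c(OC)c1)c1ccc(OC)c(OC)c1 | intermediate
5 | dimethyl 2-[bis(3,4-dimethoxyphenyl)methylidene]butanedioate | COC(=O)CC(C(=O)OC)=C(c1ccc(OC)c(OC)c1)c1ccc(OC)c(OC)c1 | intermediate
6 | N,N-dimethylmethyleneiminium iodide | C=[N+](C)C.[I-] | starting material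
7 | dimethyl 2-[bis(3,4-dimethoxyphenyl)methylidene]-3-[(dimethylamino)methyl]butanedioate (racemic) | CN(C)CC(C(=O)OC)C(C(=O)OC)=C(c1ccc(OC)c(OC)c1)c1ccc(OC)c(OC)c1 | intermediate
8 | [4,4-bis(3,4-dimethoxyphenyl)-2,3-bis(methoxycarbonyl)but-3-en-1-yl]trimethylammonium iodide (racemic, not isolated) | C[N+](C)(C)CC(C(=O)OC)C(C(=O)OC)=C(c1ccc(OC)c(OC)c1)c1ccc(OC)c(OC)c1.[I-] | intermediate
9 | dimethyl 2-[bis(3,4-dimethoxyphenyl)methylidene]-3-methylidenebutanedioate (achiral key-step precursor) | C=C(C(=O)OC)C(C(=O)OC)=C(c1ccc(OC)c(OC)c1)c1ccc(OC)c(OC)c1 | intermediate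
10 | methyl 1-(3,4-dimethoxyphenyl)-3-[hydroxy(methoxy)methylidene]-6,7-dimethoxy-3,4-dihydronaphthalene-2-carboxylate (drawn as the free enol, tin on the enol oxygen in the flask, enol geometry not defined, not isolated) | COC(O)=C1Cc2cc(OC)c(OC)cc2C(c2ccc(OC)c(OC)c2)=C1C(=O)OC | intermediate
11 | dimethyl (3R)-1-(3,4-dimethoxyphenyl)-6,7-dimethoxy-3,4-dihydronaphthalene-2,3-dicarboxylate | COC(=O)[C@@H]1Cc2cc(OC)c(OC)cc2C(c2ccc(OC)c(OC)c2)=C1C(=O)OC | intermediate
12 | dimethyl (1S,2S,3R)-1-(3,4-dimethoxyphenyl)-6,7-dimethoxy-1,2,3,4-tetrahydronaphthalene-2,3-dicarboxylate | COC(=O)[C@@H]1Cc2cc(OC)c(OC)cc2[C@H](c2ccc(OC)c(OC)c2)[C@@H]1C(=O)OC | intermediate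
13 | [(1S,2S,3R)-1-(3,4-dimethoxyphenyl)-6,7-dimethoxy-1,2,3,4-tetrahydronaphthalene-2,3-diyl]dimethanol | OC[C@@H]1Cc2cc(OC)c(OC)cc2[C@H](c2ccc(OC)c(OC)c2)[C@@H]1CO | intermediate
14 | (1S,2S,3R)-1-(3,4-dimethoxyphenyl)-6,7-dimethoxy-2,3-bis(methoxymethyl)-1,2,3,4-tetrahydronaphthalene | COC[C@@H]1Cc2cc(OC)c(OC)cc2[C@H](c2ccc(OC)c(OC)c2)[C@@H]1COC | target

Total step count: 8
Longest linear sequence: 8 steps (1 → 14)

Steps most likely to fail

Step 5 (carries the label "Proposed new method:"). Three processes could defeat it:
- weak discrimination between the two faces of the enol during proton transfer;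
- re-enolisation at C3 on the tin chelate with erosion of optical purity;
- slow ring closure because tin is tied up by the veratryl ether oxygens.

The fallback uses known chemistry and sets the stereocentre by resolution instead of catalysis. It sets out from 9. TfOH in CH2Cl2 at 0 °C is the Brønsted-acid Friedel–Crafts cyclisation established for bis(arylmethylidene)succinates. It should give racemic dimethyl 1-(3,4-dimethoxyphenyl)-6,7-dimethoxy-3,4-dihydronaphthalene-2,3-dicarboxylate F1. Preparative chromatography on a polysaccharide-based chiral stationary phase with a neutral eluent should separate this into two parts. One is 11, where the route is rejoined. The other is its mirror image dimethyl (3S)-1-(3,4-dimethoxyphenyl)-6,7-dimethoxy-3,4-dihydronaphthalene-2,3-dicarboxylate F2, which should be recyclable to the racemate by re-enolisation with the same acid.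

Step 6. Four processes could defeat it:
- sluggish hydrogen uptake at the tetrasubstituted, ester-conjugated alkene;
- palladium-induced alkene migration towards C3 with loss of configuration;
- dehydrogenation to the naphthalene;
- insufficient face selectivity.

The fallback removes the esters before the reduction. It sets out from 11.
- i-Bu2AlH (CH2Cl2, −78 → 0 °C), a non-basic reductant, should give [(3R)-1-(3,4-dimethoxyphenyl)-6,7-dimethoxy-3,4-dihydronaphthalene-2,3-diyl]dimethanol F3, in which C3–H is no longer acidic.
- NaH/MeI should give (3R)-1-(3,4-dimethoxyphenyl)-6,7-dimethoxy-2,3-bis(methoxymethyl)-3,4-dihydronaphthalene F4.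
- Hydrogenation of this ester-free styrene-type alkene over PtO2 in EtOAc, again anti to the pseudoaxial C3 substituent, should lead directly to 14. Platinum is chosen because it is less prone than palladium to cleave the allylic C–O bond and to shift alkenes.

Step 3. The shielded ambident enolate may react sluggishly, attack through its γ-carbon, or undergo retro-Mannich cleavage on warming. The fallback replaces the kinetic Mannich and elimination pair (steps 3 and 4) by a second Stobbe condensation, the standard entry to bis(alkylidene)succinates. It sets out from 5. With KOt-Bu and paraformaldehyde in THF (0 °C → rt), the reversible hydroxymethylation at C3 is followed by lactonisation onto the C2 ester. This gives methyl 4-[bis(3,4-dimethoxyphenyl)methylidene]-5-oxooxolane-3-carboxylate F5. Irreversible E1cB opening of F5 gives 2-[bis(3,4-dimethoxyphenyl)methylidene]-3-(methoxycarbonyl)but-3-enoic acid F6, so misdirected additions can revert. MeI/K2CO3 in DMF then rejoins the route at 9.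

Further compounds
F1 | step 5 | racemic dimethyl 1-(3,4-dimethoxyphenyl)-6,7-dimethoxy-3,4-dihydronaphthalene-2,3-dicarboxylate | COC(=O)C1Cc2cc(OC)c(OC)cc2C(c2ccc(OC)c(OC)c2)=C1C(=O)OC
F2 | step 5 | dimethyl (3S)-1-(3,4-dimethoxyphenyl)-6,7-dimethoxy-3,4-dihydronaphthalene-2,3-dicarboxylate | COC(=O)[C@H]1Cc2cc(OC)c(OC)cc2C(c2ccc(OC)c(OC)c2)=C1C(=O)OC
F3 | step 6 | [(3R)-1-(3,4-dimethoxyphenyl)-6,7-dimethoxy-3,4-dihydronaphthalene-2,3-diyl]dimethanol | OC[C@@H]1Cc2cc(OC)c(OC)cc2C(c2ccc(OC)c(OC)c2)=C1CO
F4 | step 6 | (3R)-1-(3,4-dimethoxyphenyl)-6,7-dimethoxy-2,3-bis(methoxymethyl)-3,4-dihydronaphthalene | COC[C@@H]1Cc2cc(OC)c(OC)cc2C(c2ccc(OC)c(OC)c2)=C1COC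
F5 | step 3 | methyl 4-[bis(3,4-dimethoxyphenyl)methylidene]-5-oxooxolane-3-carboxylate (racemic) | COC(=O)C1COC(=O)C1=C(c1ccc(OC)c(OC)c1)c1ccc(OC)c(OC)c1
F6 | step 3 | 2-[bis(3,4-dimethoxyphenyl)methylidene]-3-(methoxycarbonyl)but-3-enoic acid | C=C(C(=O)OC)C(C(=O)O)=C(c1ccc(OC)c(OC)c1)c1ccc(OC)c(OC)c1
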